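Ring B is cut at bonds B1–B6 and B3–B4, where B1 carries the diaryl ketone, B2 the OH and B6 the CH2 leading to ring C. B1 lies between an oxygen-bearing carbon and a carbon that can derive from a ketone, so B1–B3 map onto an aroylacetone and B4–B6 onto a β-keto acetal. One TiCl4-mediated [3+3] cyclocondensation of the 1-aryl-1,3-bis(trimethylsilyloxy)buta-1,3-diene made from the ring A 1,3-diketone with symmetric 1,1,5,5-tetramethoxypentan-3-one forms both bonds, aromatises ring B, installs the hindered benzophenone without acylating ring B and leaves an acetal from which the 4-hydroxypyran-2-one (ring C) is grown.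

Key step: step 5

Assumption: 1-ethyl-3,5-dimethoxybenzene and 4,4-dimethoxybut-1-yne are taken as purchasable; the target has no stereocentre, so the sp3 centres of 9, 10 and 16 are formed without control and are erased within the route.

Step 1
Reactants: 1 1-ethyl-3,5-dimethoxybenzene; 2 acetyl chloride
Product: 3 1-(2-ethyl-4,6-dimethoxyphenyl)ethan-1-one
Conditions: AlCl3 (1.1 equiv), CH2Cl2, −10 → 0 °C; ice/aq. HCl
Reagents that add atoms: none
Why: Friedel–Crafts acylation, in which the acylium ion should attack C2 of 1 (para to one methoxy group, ortho to the other, less shielded than C4 between the two methoxy groups), the new ketone deactivates the ring against a second acylation and the low temperature should spare the ortho methyl ether from AlCl3.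

Step 2
Reactants: 3 1-(2-ethyl-4,6-dimethoxyphenyl)ethan-1-one
Product: 4 1-(2-ethyl-4,6-dimethoxyphenyl)butane-1,3-dione
Conditions: NaH (3 equiv), EtOAc (5 equiv), THF, 65 °C; aq. HCl to pH 4
Reagents that add atoms: ethyl acetate, CCOC(C)=O
Why: Crossed Claisen condensation, in which the methyl group is the only enolisable position of 3, its enolate is acylated by ethyl acetate and deprotonation of the 1,3-diketone formed pulls the equilibrium forward.

Step 3
Reactants: 4 1-(2-ethyl-4,6-dimethoxyphenyl)butane-1,3-dione
Product: 6 (1Z)-1-(2-ethyl-4,6-dimethoxyphenyl)-1,3-bis(trimethylsilyloxy)buta-1,3-diene, via mono-silyl enol ether 5 (not isolated)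
Conditions: Me3SiOTf (2.3 equiv), Et3N (2.6 equiv), Et2O, 0 → 20 °C; salt layer separated, concentrated under argon, used crude at once
Reagents that add atoms: trimethylsilyl trifluoromethanesulfonate, C[Si](C)(C)OS(=O)(=O)C(F)(F)F
Why: Silyl enol ether formation by soft enolisation, in which the enolised diketone is silylated to 5, a second silyl group on the remaining carbonyl oxygen gives a delocalised oxocarbenium ion and Et3N removes a proton from its methyl group, a double silylation established for 1,3-diketones; the Z geometry follows the chelated enol and has no bearing on step 5.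

Step 4
Reactants: 7 4H-pyran-4-one
Product: 8 1,1,5,5-tetramethoxypentan-3-one
Conditions: MeOH, HC(OMe)3, cat. H2SO4, 65 °C; NaOMe quench, distillation
Reagents that add atoms: methanol, CO; trimethyl orthoformate, COC(OC)OC
Why: Acid-catalysed conjugate addition of methanol to the vinylogous ester, ring opening and acetalisation at both ends convert the pyranone into the open-chain keto bis-acetal, with the orthoformate consuming the water set free.

Step 5
Reactants: 6 (1Z)-1-(2-ethyl-4,6-dimethoxyphenyl)-1,3-bis(trimethylsilyloxy)buta-1,3-diene; 8 1,1,5,5-tetramethoxypentan-3-one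
Product: 11 [2-(2,2-dimethoxyethyl)-6-hydroxyphenyl](2-ethyl-4,6-dimethoxyphenyl)methanone, via open-chain adduct 9 (not isolated), via cyclised aldol 10 (not isolated)
Conditions: 8 (2.5 equiv), TiCl4 (2.5 equiv), CH2Cl2, −78 °C; 6 added slowly, −78 → 20 °C; cold aq. NaHCO3
Reagents that add atoms: none
Why: TiCl4 ionises one of the two identical acetals of 8 to a methoxycarbenium ion, the terminal CH2 carbon of 6 adds to it in a Mukaiyama-type step to give 9, the remaining enol ether (as its titanium diketonate) adds through its central carbon to the activated ketone to give 10, and loss of water and methanol aromatises the ring. The closest known reaction type is the TiCl4-mediated formal [3+3] cyclocondensation of 1,3-bis(silyloxy)-1,3-dienes with β-keto acetals or 3-silyloxy enones, which gives salicylates and 2-acylphenols. Ring B is closed by a 6-(enolexo)-exo-trig aldol addition that forms B1–B6 after the intermolecular step has formed B3–B4. No stereocentre is carried forward, because the sp3 centres of 9 and 10 disappear on aromatisation. The step needs the diene terminus to bond to an acetal carbon and the central carbon to the ketone carbon, which places the CH2 arm ortho to the aroyl group; this is secured because an acetal is ionised by TiCl4 faster than a ketone is attacked and the unsubstituted terminus is the most nucleophilic and least hindered carbon of 6, while the symmetry of 8 makes its two ends equivalent. An excess of 8 should suppress a second addition of 6 to the surviving acetal of 11, and the methyl ethers of ring A should be inert to TiCl4 at these temperatures.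

Step 6
Reactants: 11 [2-(2,2-dimethoxyethyl)-6-hydroxyphenyl](2-ethyl-4,6-dimethoxyphenyl)methanone
Product: 12 2-[2-(2-ethyl-4,6-dimethoxybenzoyl)-3-hydroxyphenyl]acetaldehyde
Conditions: 1 M aq. HCl, THF, 20 °C; extracted, used crude at once
Reagents that add atoms: water, O
Why: Acid-catalysed acetal hydrolysis, during which the diaryl ketone, twisted between two ortho-disubstituted rings and hydrogen-bonded to the phenol, should stay out of the reaction, and the enolisable arylacetaldehyde is not stored.

Step 7
Reactants: 13 2,2,6-trimethyl-4H-1,3-dioxin-4-one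
Product: 15 2,2-dimethyl-6-methylidene-4-(trimethylsilyloxy)-6H-1,3-dioxine, via lithium dienolate 14 (not isolated)
Conditions: LiN(iPr)2 (commercial solution, 1.1 equiv), THF, −78 °C; Me3SiCl, −78 → 20 °C; pentane, filtration, distillation
Reagents that add atoms: chlorotrimethylsilane, C[Si](C)(C)Cl
Why: Kinetic γ-deprotonation of the vinylogous ester gives the extended enolate 14, which is silylated on oxygen, the standard preparation of this silyl dienol ether.

Step 8
Reactants: 12 2-[2-(2-ethyl-4,6-dimethoxybenzoyl)-3-hydroxyphenyl]acetaldehyde; 15 2,2-dimethyl-6-methylidene-4-(trimethylsilyloxy)-6H-1,3-dioxine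
Product: 16 6-{3-[2-(2-ethyl-4,6-dimethoxybenzoyl)-3-hydroxyphenyl]-2-hydroxypropyl}-2,2-dimethyl-4H-1,3-dioxin-4-one (racemic)
Conditions: 15 (2.5 equiv), BF3·OEt2 (2 equiv), CH2Cl2, −78 °C; aq. NaHCO3
Reagents that add atoms: none
Why: Vinylogous Mukaiyama aldol addition, in which the BF3-activated aldehyde is attacked by the exocyclic CH2 terminus of 15, the non-basic conditions avoid enolisation of the arylacetaldehyde and leave the hindered ketone alone, and the new carbinol centre forms as a racemate that is removed by the oxidation of step 9.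

Step 9
Reactants: 16 6-{3-[2-(2-ethyl-4,6-dimethoxybenzoyl)-3-hydroxyphenyl]-2-hydroxypropyl}-2,2-dimethyl-4H-1,3-dioxin-4-one
Product: 17 6-{3-[2-(2-ethyl-4,6-dimethoxybenzoyl)-3-hydroxyphenyl]-2-oxopropyl}-2,2-dimethyl-4H-1,3-dioxin-4-one
Conditions: Dess–Martin periodinane (1.3 equiv), CH2Cl2, 0 → 20 °C; aq. Na2S2O3/NaHCO3
Reagents that add atoms: none
Why: Dess–Martin oxidation of the secondary alcohol under neutral conditions, which the dioxinone, the hydrogen-bonded 2-acylphenol and the methyl ethers should tolerate.

Step 10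
Reactants: 17 6-{3-[2-(2-ethyl-4,6-dimethoxybenzoyl)-3-hydroxyphenyl]-2-oxopropyl}-2,2-dimethyl-4H-1,3-dioxin-4-one
Product: 19 6-{[2-(2-ethyl-4,6-dimethoxybenzoyl)-3-hydroxyphenyl]methyl}-4-hydroxy-2H-pyran-2-one, via acylketene 18 (not isolated)
Conditions: toluene, 110 °C
Reagents that add atoms: none
Why: Thermal retro-hetero-Diels–Alder reaction of the dioxinone releases acetone and the acylketene 18, which is captured by the enol oxygen of the neighbouring ketone in a six-membered closure to give the 4-hydroxypyran-2-one, the established dioxinone route to such pyranones.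

Step 11
Reactants: 19 6-{[2-(2-ethyl-4,6-dimethoxybenzoyl)-3-hydroxyphenyl]methyl}-4-hydroxy-2H-pyran-2-one
Product: 20 6-{[2-(2-ethyl-4,6-dihydroxybenzoyl)-3-hydroxyphenyl]methyl}-4-hydroxy-2H-pyran-2-one
Conditions: BBr3 (8 equiv), CH2Cl2, −78 → 20 °C; ice-water
Reagents that add atoms: none
Why: Lewis acid cleavage of aryl methyl ethers, in which BBr3 coordinates each ether oxygen and bromide removes the methyl group, the ortho ether being helped by chelation to the ketone, while the 4-hydroxypyranone and the diaryl ketone should be inert to the reagent at or below room temperature.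

Compound list
1 | 1-ethyl-3,5-dimethoxybenzene | CCc1cc(OC)cc(OC)c1 | starting material
2 | acetyl chloride | CC(=O)Cl | starting material
3 | 1-(2-ethyl-4,6-dimethoxyphenyl)ethan-1-one | CCc1cc(OC)cc(OC)c1C(C)=O | intermediate
4 | 1-(2-ethyl-4,6-dimethoxyphenyl)butane-1,3-dione | CCc1cc(OC)cc(OC)c1C(=O)CC(C)=O | intermediate
5 | (2Z)-1-(2-ethyl-4,6-dimethoxyphenyl)-3-(trimethylsilyloxy)but-2-en-1-one (not isolated) | CCc1cc(OC)cc(OC)c1C(=O)/C=C(/C)O[Si](C)(C)C | intermediate
6 | (1Z)-1-(2-ethyl-4,6-dimethoxyphenyl)-1,3-bis(trimethylsilyloxy)buta-1,3-diene | CCc1cc(OC)cc(OC)c1/C(O[Si](C)(C)C)=C/C(=C)O[Si](C)(C)C | intermediate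
7 | 4H-pyran-4-one | O=C1C=COC=C1 | starting material
8 | 1,1,5,5-tetramethoxypentan-3-one | COC(OC)CC(=O)CC(OC)OC | intermediate
9 | (1Z)-1-(2-ethyl-4,6-dimethoxyphenyl)-5,9,9-trimethoxy-1-(trimethylsilyloxy)non-1-ene-3,7-dione (racemic at C5, not isolated) | CCc1cc(OC)cc(OC)c1/C(O[Si](C)(C)C)=C/C(=O)CC(OC)CC(=O)CC(OC)OC | intermediate
10 | 3-(2,2-dimethoxyethyl)-2-(2-ethyl-4,6-dimethoxybenzoyl)-3-hydroxy-5-methoxycyclohexan-1-one (mixture of racemic diastereomers, not isolated) | CCc1cc(OC)cc(OC)c1C(=O)C1C(=O)CC(OC)CC1(O)CC(OC)OC | intermediate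
11 | [2-(2,2-dimethoxyethyl)-6-hydroxyphenyl](2-ethyl-4,6-dimethoxyphenyl)methanone | CCc1cc(OC)cc(OC)c1C(=O)c1c(O)cccc1CC(OC)OC | intermediate
12 | 2-[2-(2-ethyl-4,6-dimethoxybenzoyl)-3-hydroxyphenyl]acetaldehyde | CCc1cc(OC)cc(OC)c1C(=O)c1c(O)cccc1CC=O | intermediate
13 | 2,2,6-trimethyl-4H-1,3-dioxin-4-one | CC1=CC(=O)OC(C)(C)O1 | starting material
14 | lithium 2,2-dimethyl-6-methylidene-6H-1,3-dioxin-4-olate (not isolated) | [Li+].C=C1C=C([O-])OC(C)(C)O1 | intermediate
15 | 2,2-dimethyl-6-methylidene-4-(trimethylsilyloxy)-6H-1,3-dioxine | C=C1C=C(O[Si](C)(C)C)OC(C)(C)O1 | intermediate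
16 | 6-{3-[2-(2-ethyl-4,6-dimethoxybenzoyl)-3-hydroxyphenyl]-2-hydroxypropyl}-2,2-dimethyl-4H-1,3-dioxin-4-one (racemic) | CCc1cc(OC)cc(OC)c1C(=O)c1c(O)cccc1CC(O)CC1=CC(=O)OC(C)(C)O1 | intermediate
17 | 6-{3-[2-(2-ethyl-4,6-dimethoxybenzoyl)-3-hydroxyphenyl]-2-oxopropyl}-2,2-dimethyl-4H-1,3-dioxin-4-one | CCc1cc(OC)cc(OC)c1C(=O)c1c(O)cccc1CC(=O)CC1=CC(=O)OC(C)(C)O1 | intermediate
18 | 6-[2-(2-ethyl-4,6-dimethoxybenzoyl)-3-hydroxyphenyl]hex-1-ene-1,3,5-trione (not isolated) | CCc1cc(OC)cc(OC)c1C(=O)c1c(O)cccc1CC(=O)CC(=O)C=C=O | intermediate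
19 | 6-{[2-(2-ethyl-4,6-dimethoxybenzoyl)-3-hydroxyphenyl]methyl}-4-hydroxy-2H-pyran-2-one | CCc1cc(OC)cc(OC)c1C(=O)c1c(O)cccc1Cc1cc(O)cc(=O)o1 | intermediate
20 | 6-{[2-(2-ethyl-4,6-dihydroxybenzoyl)-3-hydroxyphenyl]methyl}-4-hydroxy-2H-pyran-2-one | CCc1cc(O)cc(O)c1C(=O)c1c(O)cccc1Cc1cc(O)cc(=O)o1 | target

Total step count: 11.
Longest linear sequence: 9 steps (steps 1, 2, 3, 5, 6, 8, 9, 10 and 11); steps 4 and 7 are side branches.

Steps most likely to fail

Step 5. TiCl4 may ionise the second acetal as well, before or after the annulation. This could lead to elimination to enol ethers, reclosure to the pyranone or capture by the neighbouring ketone oxygen. The hindered diene may also lose its silyl groups or react through its central carbon first. The fallback sets out from 1, builds ring B by a Diels–Alder benzannulation and comes back at 11. Vilsmeier–Haack formylation of 1 (POCl3, DMF) should give 2-ethyl-4,6-dimethoxybenzaldehyde F1. Addition of lithiated 4,4-dimethoxybut-1-yne (n-BuLi, THF, −78 °C) gives racemic 1-(2-ethyl-4,6-dimethoxyphenyl)-5,5-dimethoxypent-2-yn-1-ol F2. MnO2 in CH2Cl2 oxidises it to the ynone 1-(2-ethyl-4,6-dimethoxyphenyl)-5,5-dimethoxypent-2-yn-1-one F3. The diene 1-methoxy-1-(trimethylsilyloxy)buta-1,3-diene F4 is prepared from methyl crotonate with LiN(iPr)2 and Me3SiCl. Heated with F3 in toluene (20–80 °C), its nucleophilic CH2 terminus should bond to the β-carbon of the ynone, giving the cycloadduct [2-(2,2-dimethoxyethyl)-6-methoxy-6-(trimethylsilyloxy)cyclohexa-1,4-dien-1-yl](2-ethyl-4,6-dimethoxyphenyl)methanone F5. Loss of methoxytrimethylsilane on silica gel or with a trace of acid aromatises it to 11.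

Step 8. The arylacetaldehyde may enolise and self-condense, the activated aldehyde may be captured by the neighbouring ketone oxygen, or the phenol may protodesilylate the dienol ether. The fallback sets out from 12, moves the side chain to the acid oxidation level and comes back at 17, so that steps 8 and 9 are both replaced. Pinnick oxidation (NaClO2, NaH2PO4, 2-methyl-2-butene, t-BuOH/H2O) gives 2-[2-(2-ethyl-4,6-dimethoxybenzoyl)-3-hydroxyphenyl]acetic acid F6. 1,1'-Carbonyldiimidazole in THF converts it into the acyl imidazole 2-[2-(2-ethyl-4,6-dimethoxybenzoyl)-3-hydroxyphenyl]-1-(1H-imidazol-1-yl)ethan-1-one F7. F7 is added at −78 °C to an excess of the lithium dienolate 14 (from 13 and LiN(iPr)2), one equivalent of which is consumed by the phenol. Crossed Claisen acylation at the γ-carbon should give 17.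

Step 11. The para methyl ether may cleave incompletely, and under prolonged exposure to BBr3 the activated diaryl ketone may undergo cyclodehydration with pyranone C5 or with a ring hydroxyl group. The fallback sets out from 19, replaces exhaustive Lewis acid cleavage by a staged deprotection and comes back at 20. BCl3 (CH2Cl2, −78 → 0 °C) should remove only the methyl ether ortho to the ketone through chelation, giving 6-{[2-(2-ethyl-6-hydroxy-4-methoxybenzoyl)-3-hydroxyphenyl]methyl}-4-hydroxy-2H-pyran-2-one F8. The remaining para ether is then cleaved by nucleophilic demethylation with NaSEt in DMF at about 110 °C. Under these basic conditions every acidic site is ionised, so the ketone is not activated and ring A carries no leaving group for xanthone closure; acidification gives 20.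

Further compounds
F1 | step 5 | 2-ethyl-4,6-dimethoxybenzaldehyde | CCc1cc(OC)cc(OC)c1C=O
F2 | step 5 | 1-(2-ethyl-4,6-dimethoxyphenyl)-5,5-dimethoxypent-2-yn-1-ol (racemic) | CCc1cc(OC)cc(OC)c1C(O)C#CCC(OC)OC
F3 | step 5 | 1-(2-ethyl-4,6-dimethoxyphenyl)-5,5-dimethoxypent-2-yn-1-one | CCc1cc(OC)cc(OC)c1C(=O)C#CCC(OC)OC
F4 | step 5 | 1-methoxy-1-(trimethylsilyloxy)buta-1,3-diene (mixture of geometric isomers) | C=CC=C(OC)O[Si](C)(C)C
F5 | step 5 | [2-(2,2-dimethoxyethyl)-6-methoxy-6-(trimethylsilyloxy)cyclohexa-1,4-dien-1-yl](2-ethyl-4,6-dimethoxyphenyl)methanone (racemic) | CCc1cc(OC)cc(OC)c1C(=O)C1=C(CC(OC)OC)CC=CC1(OC)O[Si](C)(C)C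
F6 | step 8 | 2-[2-(2-ethyl-4,6-dimethoxybenzoyl)-3-hydroxyphenyl]acetic acid | CCc1cc(OC)cc(OC)c1C(=O)c1c(O)cccc1CC(=O)O
F7 | step 8 | 2-[2-(2-ethyl-4,6-dimethoxybenzoyl)-3-hydroxyphenyl]-1-(1H-imidazol-1-yl)ethan-1-one | CCc1cc(OC)cc(OC)c1C(=O)c1c(O)cccc1CC(=O)n1ccnc1
F8 | step 11 | 6-{[2-(2-ethyl-6-hydroxy-4-methoxybenzoyl)-3-hydroxyphenyl]methyl}-4-hydroxy-2H-pyran-2-one | CCc1cc(OC)cc(O)c1C(=O)c1c(O)cccc1Cc1cc(O)cc(=O)o1
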